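The reading is taken at 12 h, and I start from that clock.

| flask | starting material | partner | second reagent | third reagent | temperature | time | remark |
|---|---|---|---|---|---|---|---|
| Wednesday's | 0.40 M (fed, over 8.0 h) | 0.480 M | 1.20 M | 0.400 M | 80 °C | 12 h | all else is in the flask from the start; the feed brings no volume worth counting |
| Saturday's | 0.40 M | 0.480 M | 1.20 M | 0.400 M (fed, over 8.0 h) |  | 12 h | the addition at 50 °C, then warmed to 80 °C; the feed brings no volume worth counting |
| Sunday's | 0.40 M | 0.480 M | 1.20 M | 0.400 M |  | 12 h | everything together at the start at 50 °C, warmed to 80 °C at 8.0 h |
| Friday's | 0.40 M | 0.480 M | 1.20 M | 0.400 M | 80 °C | 12 h | everything together at the start |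
| Monday's | 0.40 M | 0.480 M | 1.20 M | 0.400 M (fed, over 8.0 h) | 80 °C | 12 h | all else is in the flask from the start; the feed brings no volume worth counting |

    starting material + partner → intermediate A (k1 = 3.7 M⁻¹ h⁻¹, Ea1 = 70.0 kJ mol⁻¹)
    second reagent + intermediate A → intermediate B (k2 = 0.71 M⁻¹ h⁻¹, Ea2 = 71.0 kJ mol⁻¹)
    third reagent + intermediate B → product (k3 = 0.25 M⁻¹ h⁻¹, Ea3 = 78.0 kJ mol⁻¹)
    (constants at 80 °C)

* which flask leads in amount of product, in percent of the starting material charged ("all alike" within 1.5 percentage points) (Wednesday's / Saturday's / Sunday's / Friday's / Monday's / all alike)
* how much product is there at the end, in percent of the starting material charged: Wednesday's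
* how much product is there at the end, in percent of the starting material charged: Saturday's
* how much product is there at the end, in percent of the starting material charged: Sunday's
* how much product is there at the end, in percent of the starting material charged: Friday's
* how much product is there at the end, in percent of the starting material charged: Monday's

- the constants hold at 80 °C; other temperatures follow from the activation energies

**Clocks first.** At the charged amounts and 80 °C, starting material has a lifetime of 0.563 h against partner, and intermediate A has one of 1.17 h against second reagent. The quantity I carry is the last-step clock τ, defined as one over the product of the last step's rate constant and the charged third reagent. It is the mean lifetime of intermediate B against third reagent as charged, and at 80 °C it comes to 10.0 h. This is longer than both earlier lifetimes, so with everything in the flask from the start at 80 °C, as in Friday's flask, the last step is the rate-limiting step.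

**Friday's lag.** In Friday's flask everything is present from the start, so I take the lag L before the last step runs at full supply as the sum of the earlier lifetimes, 1.74 h. The reading then allows θ = (time − L)/τ = 1.03 clocks.

**Two ways.** The first way is pseudo-first-order: it holds third reagent at its charge, so Friday's product share is 1 − exp(−θ), or 64.2%. The second way starts from Friday's equal charges of starting material and third reagent. Intermediate B and third reagent then fall together in a second-order tail, and the share is θ/(1 + θ), or 50.6%.

**The cheat.** The two part, and the first way is the one that cheats: it spends 0.257 M of third reagent while still counting it at 0.400 M. I commit to 50.6% for Friday's as an upper estimate, since partner falls toward 0.0800 M, which lengthens the lag.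

**The forecast.** The forecast puts Friday's first at 47.5%, then Monday's at 41%, Wednesday's at 33%, Sunday's at 19.5% and Saturday's at 19.3%. Its ground is that “anything that delays it costs product”. For Friday's it stands 3.1 percentage points below my number.

**The flasks.** Friday's leads at 47.7%, followed by Monday's at 41.2%, Wednesday's at 34.0%, Sunday's at 19.9% and Saturday's at 19.8%. Friday's lies 2.9 points below my number. Friday's flask is unfinished at 12.0 h, with intermediate B still holding 51.2% of the starting material charged, after 1.20 clocks counted from the start. For Saturday's flask I count clocks from the warming at 8.0 h to 120 h, and θ/(1 + θ) gives 91.8%. Saturday's flask stands at 91.7% product, in percent of the starting material charged, at 120 h.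

Its constants belong to no real substance; the result is computed.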